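The oxolan-2-one ring is opened across two bonds, O1–C5 and C3–C4, which leads back to an (E)-alkenyl p-tolyl sulfoxide and dichloroketene. In one operation the Marino lactonisation makes both bonds: a sulfoxide-directed [3,3] shift joins the ketene carbon to C4 with sulfur-to-carbon chirality transfer, and the carboxylate closes onto C5. It exploits the fact that C5 of the lactone is an unsubstituted CH2 beside the C4 stereocentre, so C5 can carry a removable arylthio group. The precursor is a hydroazulenyl keto vinyl sulfoxide, assembled by a tertiary-radical Giese coupling with a chiral butenolide; its methyl ketone ends as the acetate.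

Key step: step 7

Assumption: the sense of induction in steps 1 and 7 follows the models in their Why lines, and the reagent enantiomers are named on that basis; ring stereocentres of 9–16 are those of 17 and are fixed by the SMILES.

Step 1
Reactants: 1 4,4-dimethylcyclohex-2-en-1-one; 2 but-3-en-1-ylmagnesium bromide
Product: 4 (3R)-3-(but-3-en-1-yl)-4,4-dimethyl-1-(trimethylsilyloxy)cyclohex-1-ene, via magnesium enolate 3 (not isolated)
Conditions: CuBr·SMe2 (5 mol %), (R,S)-Josiphos (6 mol %), t-BuOMe, −75 °C; then TMSCl, Et3N, −75 °C → rt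
Reagents that add atoms: chlorotrimethylsilane, C[Si](C)(C)Cl
Why: Copper-catalysed asymmetric conjugate addition of a Grignard reagent should set the β-stereocentre (3R) under control of the chiral ferrocenyl diphosphine, the ligand enantiomer being selected for this sense, and O-silylation of the enolate fixes the enol ether regiochemistry needed in step 2.

Step 2
Reactants: 4 (3R)-3-(but-3-en-1-yl)-4,4-dimethyl-1-(trimethylsilyloxy)cyclohex-1-ene
Product: 5 cis-fused (3aR,7aR)-7,7-dimethyl-3-methylideneoctahydro-4H-inden-4-one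
Conditions: Pd(OAc)2 (10 mol %), O2 (1 atm), DMSO, 45 °C
Reagents that add atoms: none
Why: Oxidative cycloalkenylation of a silyl enol ether by palladium diacetate (intramolecular Saegusa-type C-alkenylation), in which the palladium enolate carbon adds 5-exo-trig to the tethered alkene and β-hydride elimination leaves the exocyclic methylene, the tether forcing the new ring-fusion stereocentre cis to the existing one.

Step 3
Reactants: 5 cis-fused (3aR,7aR)-7,7-dimethyl-3-methylideneoctahydro-4H-inden-4-one
Product: 7 cis-fused (3aR,8aR)-8,8-dimethyl-3-methylideneoctahydroazulen-4(1H)-one, via α-silyl ketone 6 (not isolated)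
Conditions: TMSCHN2, BF3·OEt2, CH2Cl2, −78 → −40 °C; then 1 M HCl, THF, 0 °C
Reagents that add atoms: (trimethylsilyl)diazomethane, C[Si](C)(C)C=[N+]=[N-]
Why: Lewis-acid-promoted one-carbon ring expansion of a ketone with a diazoalkane (Tiffeneau–Demjanov type), where the bulky silyl reagent should favour migration of the unhindered CH2 over the ring-fusion methine, acid then cleaves the C–Si bond, and no stereocentre is touched.

Step 4
Reactants: 7 cis-fused (3aR,8aR)-8,8-dimethyl-3-methylideneoctahydroazulen-4(1H)-one; 8 (5R)-5-[(1R,2S,5R)-menthyloxy]furan-2(5H)-one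
Product: 9 trans-5-(menthyloxy)-4-(1,4,4-trimethyl-8-oxodecahydroazulen-1-yl)oxolan-2-one
Conditions: Fe(acac)3 (0.5 equiv), PhSiH3, EtOH/(CH2OH)2, 60 °C
Reagents that add atoms: none
Why: Hydrogen-atom-transfer-initiated reductive olefin coupling (Giese addition of the tertiary radical formed by Markovnikov H-atom delivery from an iron hydride), in which the radical should add to the butenolide β-carbon on its convex face (cis to both ring-fusion hydrogens) and anti to the menthyloxy group, setting the quaternary carbon and the adjacent CH stereocentre.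

Step 5
Reactants: 9 trans-5-(menthyloxy)-4-(1,4,4-trimethyl-8-oxodecahydroazulen-1-yl)oxolan-2-one
Product: 11 4-oxo-2-(1,4,4-trimethyl-8-methylidenedecahydroazulen-1-yl)pentanal, via bis-methylidene enol ether 10 (not isolated)
Conditions: Cp2TiMe2 (5 equiv), toluene, 75 °C, dark; then oxalic acid, THF/H2O, 0 °C
Reagents that add atoms: bis(cyclopentadienyl)dimethyltitanium, C[Ti](C)(C1C=CC=C1)C1C=CC=C1; water, O
Why: Petasis methylenation converts the hindered ketone into the exocyclic alkene and the lactone carbonyl into an enol ether without base, so the α-stereocentres are kept, and mild aqueous acid then opens the enol ether acetal to the methyl ketone and the aldehyde with loss of menthol.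

Step 6
Reactants: 11 4-oxo-2-(1,4,4-trimethyl-8-methylidenedecahydroazulen-1-yl)pentanal; 12 (R)-methyl p-tolyl sulfoxide
Product: 14 (5E)-6-[(R)-4-methylbenzenesulfinyl]-4-(1,4,4-trimethyl-8-methylidenedecahydroazulen-1-yl)hex-5-en-2-one, via sulfinylmethylphosphonate 13 (not isolated)
Conditions: 12, LDA (2.1 equiv), THF, −78 °C; ClP(O)(OEt)2; then 11, −78 °C → rt
Reagents that add atoms: none
Why: One-pot Horner–Wadsworth–Emmons olefination with the α-phosphoryl sulfoxide anion made in the flask should react only at the aldehyde and give the E-alkene from this α-branched substrate, the sulfur configuration being retained because no bond to sulfur is broken.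

Step 7
Reactants: 14 (5E)-6-[(R)-4-methylbenzenesulfinyl]-4-(1,4,4-trimethyl-8-methylidenedecahydroazulen-1-yl)hex-5-en-2-one
Product: 15 trans-3,3-dichloro-5-[(4-methylphenyl)sulfanyl]-4-[3-oxo-1-(1,4,4-trimethyl-8-methylidenedecahydroazulen-1-yl)butyl]oxolan-2-one
Conditions: Cl3CCOCl (slow addition), Zn–Cu couple, THF, −45 → 0 °C
Reagents that add atoms: trichloroacetyl chloride, ClC(Cl)(Cl)C(Cl)=O
Why: Marino lactonisation (the additive Pummerer reaction of an alkenyl sulfoxide with dichloroketene, which is the closest known reaction type): the sulfinyl oxygen adds to the ketene carbonyl to give an acyloxysulfonium enolate, and a [3,3]-sigmatropic shift then forms the C3–C4 bond and breaks S–O. The carboxylate so released closes 5-exo-trig onto the thionium carbon and forms the O1–C5 bond, the sulfinyl oxygen becoming the ring oxygen. The C4 stereocentre is set by the sulfur stereocentre through a chair transition state with the p-tolyl group and the E-alkene substituent pseudo-equatorial, so the R sulfoxide on the E alkene should deliver the required face. The C5 centre (arylthio trans to the side chain, from suprafacial addition across the E alkene) is erased in step 8. The step needs chemoselectivity for the sulfoxide over the exocyclic methylene (possible [2+2] cycloaddition) and the methyl ketone, which the high nucleophilicity of the sulfinyl oxygen at −45 °C and a low stationary ketene concentration should secure. It also needs reagent control over the neighbouring side-chain stereocentre, which the tight cyclic transition state should provide.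

Step 8
Reactants: 15 trans-3,3-dichloro-5-[(4-methylphenyl)sulfanyl]-4-[3-oxo-1-(1,4,4-trimethyl-8-methylidenedecahydroazulen-1-yl)butyl]oxolan-2-one
Product: 16 4-[3-oxo-1-(1,4,4-trimethyl-8-methylidenedecahydroazulen-1-yl)butyl]oxolan-2-one
Conditions: Bu3SnH (6 equiv), AIBN (cat.), toluene, 100 °C
Reagents that add atoms: none
Why: Radical chain reduction with tributyltin hydride should remove both α-chlorines and the anomeric arylthio group by C–Cl and C–S homolysis, a high hydride concentration outrunning cyclisation onto the alkene and the C4 stereocentre staying untouched.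

Step 9
Reactants: 16 4-[3-oxo-1-(1,4,4-trimethyl-8-methylidenedecahydroazulen-1-yl)butyl]oxolan-2-one
Product: 17 (4R)-4-{(1R)-2-acetoxy-1-[(1R,3aR,8aS)-1,4,4-trimethyl-8-methylidenedecahydroazulen-1-yl]ethyl}oxolan-2-one
Conditions: Me3SiOOSiMe3, TMSOTf (10 mol %), CH2Cl2, −40 → −20 °C
Reagents that add atoms: bis(trimethylsilyl) peroxide, C[Si](C)(C)OO[Si](C)(C)C
Why: Baeyer–Villiger oxidation under aprotic silyl peroxide conditions, in which the primary alkyl group should migrate in preference to methyl to give the acetate and the isolated 1,1-disubstituted alkene should not be epoxidised.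

Compound list
1 | 4,4-dimethylcyclohex-2-en-1-one | CC1(C)CCC(=O)C=C1 | starting material
2 | but-3-en-1-ylmagnesium bromide | C=CCC[Mg]Br | starting material
3 | bromomagnesium (3R)-3-(but-3-en-1-yl)-4,4-dimethylcyclohex-1-en-1-olate | Br[Mg]OC1=C[C@@H](CCC=C)C(C)(C)CC1 | intermediate
4 | (3R)-3-(but-3-en-1-yl)-4,4-dimethyl-1-(trimethylsilyloxy)cyclohex-1-ene | C[Si](C)(C)OC1=C[C@@H](CCC=C)C(C)(C)CC1 | intermediate
5 | cis-fused (3aR,7aR)-7,7-dimethyl-3-methylideneoctahydro-4H-inden-4-one | O=C1CCC(C)(C)[C@@H]2CCC(=C)[C@H]12 | intermediate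
6 | (3aR,8aR)-8,8-dimethyl-3-methylidene-5-(trimethylsilyl)octahydroazulen-4(1H)-one, both epimers at C5 | O=C1C([Si](C)(C)C)CCC(C)(C)[C@@H]2CCC(=C)[C@H]12 | intermediate
7 | cis-fused (3aR,8aR)-8,8-dimethyl-3-methylideneoctahydroazulen-4(1H)-one | O=C1CCCC(C)(C)[C@@H]2CCC(=C)[C@H]12 | intermediate
8 | (5R)-5-[(1R,2S,5R)-menthyloxy]furan-2(5H)-one | O=C1C=C[C@@H](O1)O[C@@H]2C[C@H](C)CC[C@H]2C(C)C | starting material
9 | trans-5-(menthyloxy)-4-(1,4,4-trimethyl-8-oxodecahydroazulen-1-yl)oxolan-2-one; acetal carbon R, azulenyl C1 substituent cis to H-3a and H-8a | O=C1CCCC(C)(C)[C@@H]2CC[C@@](C)([C@@H]3CC(=O)O[C@H]3O[C@@H]4C[C@H](C)CC[C@H]4C(C)C)[C@H]12 | intermediate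
10 | 5-(menthyloxy)-2-methylidene-4-(1,4,4-trimethyl-8-methylidenedecahydroazulen-1-yl)oxolane, stereocentres as in 9 | C=C1CCCC(C)(C)[C@@H]2CC[C@@](C)([C@@H]3CC(=C)O[C@H]3O[C@@H]4C[C@H](C)CC[C@H]4C(C)C)[C@H]12 | intermediate
11 | 4-oxo-2-(1,4,4-trimethyl-8-methylidenedecahydroazulen-1-yl)pentanal, stereocentres as in 9 | C=C1CCCC(C)(C)[C@@H]2CC[C@@](C)([C@H](CC(C)=O)C=O)[C@H]12 | intermediate
12 | (R)-methyl p-tolyl sulfoxide | C[S@@](=O)c1ccc(C)cc1 | starting material
13 | diethyl {[(S)-4-methylbenzenesulfinyl]methyl}phosphonate | CCOP(=O)(OCC)C[S@@](=O)c1ccc(C)cc1 | intermediate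
14 | (5E)-6-[(R)-4-methylbenzenesulfinyl]-4-(1,4,4-trimethyl-8-methylidenedecahydroazulen-1-yl)hex-5-en-2-one | C=C1CCCC(C)(C)[C@@H]2CC[C@@](C)([C@H](CC(C)=O)/C=C/[S@@](=O)c3ccc(C)cc3)[C@H]12 | intermediate
15 | trans-3,3-dichloro-5-[(4-methylphenyl)sulfanyl]-4-[3-oxo-1-(1,4,4-trimethyl-8-methylidenedecahydroazulen-1-yl)butyl]oxolan-2-one | C=C1CCCC(C)(C)[C@@H]2CC[C@@](C)([C@H](CC(C)=O)[C@@H]3[C@@H](Sc4ccc(C)cc4)OC(=O)C3(Cl)Cl)[C@H]12 | intermediate
16 | 4-[3-oxo-1-(1,4,4-trimethyl-8-methylidenedecahydroazulen-1-yl)butyl]oxolan-2-one, stereocentres as in 17 | C=C1CCCC(C)(C)[C@@H]2CC[C@@](C)([C@H](CC(C)=O)[C@@H]3COC(=O)C3)[C@H]12 | intermediate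
17 | (4R)-4-{(1R)-2-acetoxy-1-[(1R,3aR,8aS)-1,4,4-trimethyl-8-methylidenedecahydroazulen-1-yl]ethyl}oxolan-2-one | C=C1CCCC(C)(C)[C@@H]2CC[C@@](C)([C@H](COC(C)=O)[C@@H]3COC(=O)C3)[C@H]12 | target

Total step count: 9. Longest linear sequence: 9 steps (1 → 17).

Steps most likely to fail

Step 7. Dichloroketene may add [2+2] to the exocyclic methylene in competition with attack of the sulfinyl oxygen, and the neighbouring stereocentre may erode the facial control exerted by sulfur. The fallback sets out from 14 and builds the lactone stepwise by an additive Pummerer reaction with a silyl ketene acetal, which involves no free ketene. Treatment of 14 with CH2=C(OMe)OTBS and ZnI2 (cat.) in MeCN would give the γ-siloxy γ-arylthio ester F1, the C4 configuration again having to come from the sulfur stereocentre. 1 M HCl in THF would unmask the aldehyde ester F2. NaBH(OAc)3 would reduce the aldehyde in the presence of the methyl ketone to the hydroxy ester F3. PPTS in toluene would close the lactone, and the route is rejoined at 16.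

Step 9. Criegee migration of a primary alkyl group is slow, so Lewis-acid-induced isomerisation of the exocyclic alkene or incomplete conversion may take over. The fallback sets out from 16 and accepts oxidation of both functions. Trifluoroperacetic acid (from (CF3CO)2O and urea·H2O2, Na2HPO4, CH2Cl2, 0 °C) would give the spiro-epoxy acetate F4 by Baeyer–Villiger oxidation and epoxidation. Deoxygenation of the epoxide with Ph3P=Se and CF3CO2H in CH2Cl2 would restore the methylene and arrive at 17.

Step 4. The tertiary radical may be reduced or may isomerise the alkene before it is captured, and face selection at the butenolide may be poor under the iron hydride conditions. The fallback sets out from 7 and generates the same radical by photoredox fragmentation of a tertiary oxalate. Mukaiyama hydration (Mn(dpm)3 cat., PhSiH3, O2, i-PrOH, 0 °C) would give the tertiary alcohol F5. ClCOCO2Me, Et3N and DMAP would give the methyl oxalate F6, and CsOH·H2O (1 equiv) in THF/H2O the caesium oxalate F7. Irradiation of F7 with 8, [Ir(dF(CF3)ppy)2(dtbbpy)]PF6 (1 mol %) and water in DME/DMF (blue LEDs, 60 °C) would give the Giese adduct, and the route is rejoined at 9.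

Further compounds
F1 | step 7 | methyl 4-(tert-butyldimethylsilyloxy)-4-[(4-methylphenyl)sulfanyl]-3-[3-oxo-1-(1,4,4-trimethyl-8-methylidenedecahydroazulen-1-yl)butyl]butanoate, both epimers at C4 | C=C1CCCC(C)(C)[C@@H]2CC[C@@](C)([C@H](CC(C)=O)[C@@H](CC(=O)OC)C(O[Si](C)(C)C(C)(C)C)Sc3ccc(C)cc3)[C@H]12
F2 | step 7 | methyl 3-formyl-6-oxo-4-(1,4,4-trimethyl-8-methylidenedecahydroazulen-1-yl)heptanoate | C=C1CCCC(C)(C)[C@@H]2CC[C@@](C)([C@H](CC(C)=O)[C@@H](CC(=O)OC)C=O)[C@H]12
F3 | step 7 | methyl 3-(hydroxymethyl)-6-oxo-4-(1,4,4-trimethyl-8-methylidenedecahydroazulen-1-yl)heptanoate | C=C1CCCC(C)(C)[C@@H]2CC[C@@](C)([C@H](CC(C)=O)[C@@H](CC(=O)OC)CO)[C@H]12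
F4 | step 9 | spiro-epoxide of 17 at the exocyclic methylene, both epimers at the spiro carbon | O1CC12CCCC(C)(C)[C@@H]3CC[C@@](C)([C@H](COC(C)=O)[C@@H]4COC(=O)C4)[C@H]23
F5 | step 4 | cis-fused 3-hydroxy-3,8,8-trimethyloctahydroazulen-4(1H)-one, both epimers at C3 | O=C1CCCC(C)(C)[C@@H]2CCC(C)(O)[C@H]12
F6 | step 4 | methyl 1,4,4-trimethyl-8-oxodecahydroazulen-1-yl oxalate | O=C1CCCC(C)(C)[C@@H]2CCC(C)(OC(=O)C(=O)OC)[C@H]12
F7 | step 4 | caesium 1,4,4-trimethyl-8-oxodecahydroazulen-1-yl oxalate | O=C1CCCC(C)(C)[C@@H]2CCC(C)(OC(=O)C(=O)[O-])[C@H]12.[Cs+]
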